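## Retrosynthetic overview

1. The target comes from its hexa-O-benzyl ether by hydrogenolysis; no ring changes.
2. Both stereocentres (C2, C3) come from a flat 3-hydroxyflavylium salt by a new one-pot reductive dearomatisation with dynamic kinetic resolution.
3. Ring C, the only ring built, is closed through the O1–C2 bond: a phenolic OH adds to the ketone carbon of an α-hydroxychalcone and water is lost. The chalcone arises in the same flask from a salicylaldehyde and an aryl hydroxymethyl ketone.
4. The C7–O ester bond is made first, on the unique para-OH of 2,4,6-trihydroxybenzaldehyde. The two remaining ortho-OH groups are equivalent, so ring closure can only give the 5-OH/7-O-gallate pattern.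
5. Rings A and B are bought as phloroglucinol- and gallic-acid-derived building blocks.

Assumption: the three starting materials are taken as catalogue chemicals, and the induction in step 4 is rationalised by the arene-recognition model of RuCl(TsDPEN)(arene) transfer-hydrogenation catalysts (ring A in the aryl pocket); the ligand hand observed to furnish the drawn configuration is the one used.

## Route

Step 1
Reactants: 1 phloroglucinaldehyde (2,4,6-trihydroxybenzaldehyde); 2 tri-O-benzylgallic acid (3,4,5-tris(benzyloxy)benzoic acid)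
Product: 3 galloylated aldehyde 4-formyl-3,5-dihydroxyphenyl 3,4,5-tris(benzyloxy)benzoate
Conditions: 2 (1.0 equiv), 1 (1.3 equiv), N,N'-diisopropylcarbodiimide (DIC, 1.05 equiv), DMAP (10 mol%), THF, −20 → 0 °C
Reagents that add atoms: none
Why: Steglich esterification; the para-OH is the only hydroxyl that is unhindered and outside the OH···O=CH chelate, so the bulky acylpyridinium should acylate it preferentially (excess 1 suppresses diacylation), and this one C–O bond defines the later 7-O-gallate/5-OH pattern; no stereocentre.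

Step 2
Reactants: 4 tri-O-benzylgallaldehyde (3,4,5-tris(benzyloxy)benzaldehyde)
Product: 5 aryl ketol 2-hydroxy-1-[3,4,5-tris(benzyloxy)phenyl]ethan-1-one
Conditions: (CH2O)n (3 equiv), 3-benzyl-5-(2-hydroxyethyl)-4-methylthiazolium chloride (10 mol%), iPr2NEt (20 mol%), THF, 60 °C
Reagents that add atoms: paraformaldehyde, as formaldehyde (C=O)
Why: NHC-catalysed cross-acyloin reaction (hydroxymethylation), in which the Breslow intermediate of the aryl aldehyde adds to the more electrophilic formaldehyde to give the hydroxymethyl ketone; no stereocentre.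

Step 3
Reactants: 3 galloylated aldehyde; 5 aryl ketol
Product: 7 flavylium chloride 3,5-dihydroxy-7-[3,4,5-tris(benzyloxy)benzoyloxy]-2-[3,4,5-tris(benzyloxy)phenyl]chromenylium chloride, via α-hydroxychalcone 6 (not isolated)
Conditions: dry HCl (g), EtOAc, 0 °C, 48 h; precipitation with dry Et2O under Ar
Reagents that add atoms: hydrogen chloride (Cl)
Why: Robinson-type flavylium synthesis, in which acid-catalysed aldol condensation gives chalcone 6, either of its two equivalent ortho-OH groups then attacks the ketone carbon (O1–C2 bond) and loss of water aromatises ring C, so the ester necessarily ends at C7 and the free OH at C5; no stereocentre is formed, and benzyl ethers and the aryl ester tolerate anhydrous HCl.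

Step 4
Reactants: 7 flavylium chloride
Product: 10 benzyl-protected flavan-3-ol (2R,3R)-3,5-dihydroxy-2-[3,4,5-tris(benzyloxy)phenyl]chroman-7-yl 3,4,5-tris(benzyloxy)benzoate, via enol 8 (not isolated), via flavan-3-one 9 (not isolated)
Conditions: RuCl(TsDPEN)(p-cymene) (2 mol%, enantiomer chosen for the 2R,3R configuration of 10), HCO2H/Et3N (1:1, 6 equiv), CH2Cl2, 0 → 25 °C, slow addition of 7, Ar
Reagents that add atoms: none
Why: Proposed new method: an anthocyanidin-reductase-like double hydride transfer in which the divalent ruthenium hydride formed from the precatalyst and formate first reduces the flavylium cation at C4 (or C2) to enol 8, which ketonises to flavan-3-one 9 whose C2–H (α-keto, benzylic, α-oxygen) epimerises rapidly through that same enol, so that bifunctional outer-sphere hydride delivery to the matched (2R)-ketone on the face anti to the C2 aryl group sets C3 (R) and fixes C2 (R) together as the cis alcohol by dynamic kinetic resolution, slow addition keeping the acyl-activated flavylium from accumulating; the closest known reaction types are asymmetric transfer hydrogenation with dynamic kinetic resolution of α-substituted cyclic ketones and hydride reduction of flavylium salts to flavenes.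

Step 5
Reactants: 10 benzyl-protected flavan-3-ol
Product: 11 epigallocatechin 7-O-gallate [(2R,3R)-3,5-dihydroxy-2-(3,4,5-trihydroxyphenyl)chroman-7-yl 3,4,5-trihydroxybenzoate]
Conditions: H2 (1 atm), Pd(OH)2/C (20 wt%), THF/MeOH 1:1, 25 °C, work-up under N2
Reagents that add atoms: none
Why: Catalytic hydrogenolysis of the six benzyl ethers under neutral conditions, which leaves the aryl gallate ester, the benzylic C2–O1 bond and both stereocentres untouched, as in the last step of benzyl-protected catechin gallate syntheses.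

## Compound list

1 | 2,4,6-trihydroxybenzaldehyde (phloroglucinaldehyde) | O=Cc1c(O)cc(O)cc1O | starting material
2 | 3,4,5-tris(benzyloxy)benzoic acid | OC(=O)c1cc(OCc2ccccc2)c(OCc2ccccc2)c(OCc2ccccc2)c1 | starting material
3 | 4-formyl-3,5-dihydroxyphenyl 3,4,5-tris(benzyloxy)benzoate | O=Cc1c(O)cc(OC(=O)c2cc(OCc3ccccc3)c(OCc3ccccc3)c(OCc3ccccc3)c2)cc1O | intermediate
4 | 3,4,5-tris(benzyloxy)benzaldehyde | O=Cc1cc(OCc2ccccc2)c(OCc2ccccc2)c(OCc2ccccc2)c1 | starting material
5 | 2-hydroxy-1-[3,4,5-tris(benzyloxy)phenyl]ethan-1-one | O=C(CO)c1cc(OCc2ccccc2)c(OCc2ccccc2)c(OCc2ccccc2)c1 | intermediate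
6 | α-hydroxychalcone: 4-{(1E)-2-hydroxy-3-oxo-3-[3,4,5-tris(benzyloxy)phenyl]prop-1-en-1-yl}-3,5-dihydroxyphenyl 3,4,5-tris(benzyloxy)benzoate | O=C(Oc1cc(O)c(/C=C(/O)C(=O)c2cc(OCc3ccccc3)c(OCc3ccccc3)c(OCc3ccccc3)c2)c(O)c1)c1cc(OCc2ccccc2)c(OCc2ccccc2)c(OCc2ccccc2)c1 | intermediate
7 | 3,5-dihydroxy-7-[3,4,5-tris(benzyloxy)benzoyloxy]-2-[3,4,5-tris(benzyloxy)phenyl]chromenylium chloride | [Cl-].O=C(Oc1cc(O)c2cc(O)c(-c3cc(OCc4ccccc4)c(OCc4ccccc4)c(OCc4ccccc4)c3)[o+]c2c1)c1cc(OCc2ccccc2)c(OCc2ccccc2)c(OCc2ccccc2)c1 | intermediate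
8 | enol: 3,5-dihydroxy-2-[3,4,5-tris(benzyloxy)phenyl]-4H-chromen-7-yl 3,4,5-tris(benzyloxy)benzoate | O=C(Oc1cc(O)c2c(c1)OC(c1cc(OCc3ccccc3)c(OCc3ccccc3)c(OCc3ccccc3)c1)=C(O)C2)c1cc(OCc2ccccc2)c(OCc2ccccc2)c(OCc2ccccc2)c1 | intermediate
9 | flavan-3-one: 5-hydroxy-3-oxo-2-[3,4,5-tris(benzyloxy)phenyl]chroman-7-yl 3,4,5-tris(benzyloxy)benzoate (C2 epimerises freely, so no descriptor) | O=C(Oc1cc(O)c2c(c1)OC(c1cc(OCc3ccccc3)c(OCc3ccccc3)c(OCc3ccccc3)c1)C(=O)C2)c1cc(OCc2ccccc2)c(OCc2ccccc2)c(OCc2ccccc2)c1 | intermediate
10 | (2R,3R)-3,5-dihydroxy-2-[3,4,5-tris(benzyloxy)phenyl]chroman-7-yl 3,4,5-tris(benzyloxy)benzoate (2,3-cis) | O=C(Oc1cc(O)c2c(c1)O[C@H](c1cc(OCc3ccccc3)c(OCc3ccccc3)c(OCc3ccccc3)c1)[C@H](O)C2)c1cc(OCc2ccccc2)c(OCc2ccccc2)c(OCc2ccccc2)c1 | intermediate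
11 | epigallocatechin 7-O-gallate, (2R,3R)-3,5-dihydroxy-2-(3,4,5-trihydroxyphenyl)chroman-7-yl 3,4,5-trihydroxybenzoate (2,3-cis) | O=C(Oc1cc(O)c2c(c1)O[C@H](c1cc(O)c(O)c(O)c1)[C@H](O)C2)c1cc(O)c(O)c(O)c1 | target

## Step count and risks

Total step count: 5 (steps 1 and 2 run in parallel). Longest linear sequence: 4 steps (1, 3, 4, 5).

The three steps most likely to fail, with the most uncertain first:

**Step 4, the new reduction.** It can fail in three ways: the enol may be trapped through its C2 oxocarbenium ion before it ketonises, which erodes cis selectivity and ee; the catalyst may discriminate poorly between the ketone enantiomers; or the activated 7-O-ester may transfer its acyl group before the cation is reduced. The fallback uses known chemistry, sets out from 7 and comes back at 11. Compound 7 is hydrogenated over Pd(OH)2/C under H2 in MeOH/EtOAc containing a little AcOH. This is the classical hydrogenation of an anthocyanidin chloride to an epi-flavan-3-ol: syn addition of hydrogen to ring C gives the 2,3-cis product while the six benzyl ethers are cleaved in the same flask. The product is the racemate, that is 11 together with its mirror image, the (2S,3S)-enantiomer F4. Preparative HPLC on amylose tris(3,5-dimethylphenylcarbamate) then delivers 11.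

**Step 1, site-selective esterification.** The ortho-OH groups may compete, giving regioisomers and diesters. The fallback sets out from 1 and comes back at 3. Compound 1 is acylated exhaustively with 3.3 equiv of 2 (DIC, DMAP, CH2Cl2) to the tris-ester 2-formylbenzene-1,3,5-triyl tris[3,4,5-tris(benzyloxy)benzoate] F1. The two esters that flank the formyl group are then removed by methanolysis (MeOH, catalytic imidazole, THF, 0 °C). This relies on the hemiacetal of the neighbouring aldehyde delivering the nucleophile intramolecularly to the ortho esters only, and on their cleavage restoring the chelated ortho-hydroxyaldehyde, so the para ester survives and 3 is obtained.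

**Step 3, flavylium formation.** The free ketol 5 may dimerise or isomerise in acid faster than it condenses. The fallback sets out from 5 (with 3) and comes back at 7. Compound 5 is acetylated (Ac2O, pyridine) to the ketol acetate 2-oxo-2-[3,4,5-tris(benzyloxy)phenyl]ethyl acetate F2, which cannot self-condense. F2 is condensed with 3 in HCl-saturated EtOAc to the 3-acetoxyflavylium chloride F3. Brief treatment with methanolic HCl at 0 °C transesterifies the small, strongly activated 3-O-acetyl group in preference to the bulkier electron-rich 7-O-aroyl ester and returns 7.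

## Further compounds

F1 | step 1 | 2-formylbenzene-1,3,5-triyl tris[3,4,5-tris(benzyloxy)benzoate] | O=Cc1c(OC(=O)c2cc(OCc3ccccc3)c(OCc3ccccc3)c(OCc3ccccc3)c2)cc(OC(=O)c2cc(OCc3ccccc3)c(OCc3ccccc3)c(OCc3ccccc3)c2)cc1OC(=O)c1cc(OCc2ccccc2)c(OCc2ccccc2)c(OCc2ccccc2)c1
F2 | step 3 | 2-oxo-2-[3,4,5-tris(benzyloxy)phenyl]ethyl acetate | CC(=O)OCC(=O)c1cc(OCc2ccccc2)c(OCc2ccccc2)c(OCc2ccccc2)c1
F3 | step 3 | 3-acetoxy-5-hydroxy-7-[3,4,5-tris(benzyloxy)benzoyloxy]-2-[3,4,5-tris(benzyloxy)phenyl]chromenylium chloride | [Cl-].CC(=O)Oc1cc2c(O)cc(OC(=O)c3cc(OCc4ccccc4)c(OCc4ccccc4)c(OCc4ccccc4)c3)cc2[o+]c1-c1cc(OCc2ccccc2)c(OCc2ccccc2)c(OCc2ccccc2)c1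
F4 | step 4 | (2S,3S)-3,5-dihydroxy-2-(3,4,5-trihydroxyphenyl)chroman-7-yl 3,4,5-trihydroxybenzoate (mirror image of 11) | O=C(Oc1cc(O)c2c(c1)O[C@@H](c1cc(O)c(O)c(O)c1)[C@@H](O)C2)c1cc(O)c(O)c(O)c1
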